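Assumption: atoms are called C1–C15 by germacrane numbering (C1 ketone, C4=C5 Z-alkene with the methyl on C4, C6 lactone carbinol, C7=C11 butenolide alkene, C8 ester carbinol, C9 free carbinol, C10 methyl-bearing carbon, C12 lactone carbonyl, C13 acetoxymethyl carbon); in step 7 the ProPhenol enantiomer is the one shown by Mosher analysis to give the S carbinol.

**Retrosynthetic overview**
1. The C13 acetate and C8 methacrylate go on last; the methacrylate is installed with inversion at C8.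
2. The ten-membered ring is closed second, at C7–C8, by intramolecular Nozaki–Hiyama–Kishi addition of a β-iodobutenolide (a β-acylvinyl donor) to the C8 aldehyde.
3. The butenolide ring is made first: propargylic carbonate → allenoate (Pd/CO) → iodolactonization, which relays the C6 configuration.
4. Key union C3–C4: Pd-catalysed ring-opening coupling of a cyclopropanol (ketone homoenolate, nucleophilic at C3) with a (Z)-alkenyl iodide (C4); this fixes the Z-alkene and unveils the C1 ketone.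
5. The cyclopropanol comes from dimethyl (R)-malate (C9/C10 by Fráter–Seebach methylation, C2/C3 from EtMgBr); the alkenyl iodide comes from but-2-yn-1-ol and a silyl propargyl ether (C6 by asymmetric alkynylation).

**Route**

Step 1
Reactants: 1 dimethyl (R)-malate
Product: 2 dimethyl (2R,3S)-2-hydroxy-3-methylbutanedioate
Conditions: LiN(SiMe3)2 (2.2 equiv), THF, −78 °C; then MeI, −78 to −20 °C
Reagents that add atoms: iodomethane, IC
Why: Fráter–Seebach alkylation: the dilithio alkoxide–enolate is a rigid chelate and MeI attacks the enolate face anti to the alkoxide-bearing centre, setting the new methyl centre (future C10, S) anti to the hydroxyl (about 9:1), while the carbinol (future C9, R) comes from (R)-malate.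

Step 2
Reactants: 2 dimethyl (2R,3S)-2-hydroxy-3-methylbutanedioate
Product: 3 methyl (2S,3R)-3,4-dihydroxy-2-methylbutanoate
Conditions: BH3·SMe2 (1.05 equiv), NaBH4 (5 mol %), THF, 0 °C to rt; MeOH quench; used crude
Reagents that add atoms: none
Why: Hydroxyl-directed chemoselective borane reduction: the free hydroxyl forms an alkoxyborane that delivers hydride only to the adjacent ester, so the remote ester and both stereocentres are untouched.

Step 3
Reactants: 3 methyl (2S,3R)-3,4-dihydroxy-2-methylbutanoate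
Product: 4 methyl (2S,3R)-2-methyl-3,4-bis(triethylsilyloxy)butanoate
Conditions: Et3SiCl (2.4 equiv), imidazole, DMF, 0 °C
Reagents that add atoms: chlorotriethylsilane, CC[Si](Cl)(CC)CC
Why: Silyl ether formation: imidazole-promoted silylation caps both hydroxyls before the γ-hydroxy ester can lactonize, and gives a primary silyl ether that can later be oxidized selectively beside the secondary one.

Step 4
Reactants: 4 methyl (2S,3R)-2-methyl-3,4-bis(triethylsilyloxy)butanoate
Product: 5 1-[(2S,3R)-3,4-bis(triethylsilyloxy)butan-2-yl]cyclopropan-1-ol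
Conditions: EtMgBr (3 equiv), Ti(OiPr)4 (0.3 equiv), THF, 0 °C to rt
Reagents that add atoms: ethylmagnesium bromide, CC[Mg]Br
Why: Kulinkovich cyclopropanation: the titanacyclopropane from EtMgBr and Ti(OiPr)4 adds twice to the ester carbonyl as a 1,2-dicarbanion, turning it into a 1-substituted cyclopropanol (a latent ketone homoenolate carrying C1–C3) without epimerizing the α-centre.

Step 5
Reactants: 6 but-2-yn-1-ol
Product: 8 (Z)-3-iodobut-2-en-1-ol, via cyclic alkenylaluminate 7 (not isolated)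
Conditions: NaAlH2(OCH2CH2OMe)2 (1.1 equiv), THF, 0 °C to rt; then I2, −78 to 0 °C
Reagents that add atoms: iodine, I-I
Why: Hydroxyl-directed trans-hydroalumination then iodinolysis: the aluminium alkoxide delivers hydride to C2 and places aluminium on C3 in a five-membered ring, and iodine replaces the C–Al bond with retention, so iodine ends cis to CH2OH (the future C4=C5 Z geometry).

Step 6
Reactants: 8 (Z)-3-iodobut-2-en-1-ol
Product: 9 (Z)-3-iodobut-2-enal
Conditions: MnO2 (15 equiv), CH2Cl2, rt, dark; used at once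
Reagents that add atoms: none
Why: MnO2 oxidation of an allylic alcohol: the neutral heterogeneous oxidant gives the enal without over-oxidation or Z-to-E isomerization of the iodoalkene.

Step 7
Reactants: 9 (Z)-3-iodobut-2-enal; 10 tert-butyldimethyl(prop-2-yn-1-yloxy)silane
Product: 11 (2Z,4S)-7-[(tert-butyldimethylsilyl)oxy]-2-iodohept-2-en-5-yn-4-ol
Conditions: ZnMe2 (3 equiv), ProPhenol ligand (20 mol %), Ph3PO (40 mol %), toluene, 0 to 4 °C
Reagents that add atoms: none
Why: Catalytic asymmetric aldehyde alkynylation (dinuclear zinc–ProPhenol catalysis): the alkynylzinc made from 10 and ZnMe2 adds to the enal carbonyl inside the chiral dizinc pocket, so the new C6 carbinol is set S by catalyst control while the alkenyl iodide is inert.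

Step 8
Reactants: 5 1-[(2S,3R)-3,4-bis(triethylsilyloxy)butan-2-yl]cyclopropan-1-ol; 11 (2Z,4S)-7-[(tert-butyldimethylsilyl)oxy]-2-iodohept-2-en-5-yn-4-ol
Product: 12 (2R,3S,7Z,9S)-12-[(tert-butyldimethylsilyl)oxy]-9-hydroxy-3,7-dimethyl-1,2-bis[(triethylsilyl)oxy]dodec-7-en-10-yn-4-one
Conditions: Pd(OAc)2 (5 mol %), XPhos (10 mol %), K3PO4 (2 equiv), toluene, 60 °C
Reagents that add atoms: none
Why: Proposed new method: zerovalent palladium inserts with retention into the C–I bond of 11, the resulting alkenylpalladium iodide (divalent palladium) exchanges iodide for the cyclopropoxide of 5, strain-driven β-carbon elimination gives a β-ketoalkylpalladium (ketone homoenolate, nucleophilic at C3), and the bulky biarylphosphine makes C(sp3)–C(sp2) reductive elimination faster than β-hydride elimination, so the C3–C4 bond forms with the Z geometry kept and the C1 ketone unveiled with no new stereocentre; the closest known reaction type is the Pd-catalysed ring-opening cross-coupling of cyclopropanols with aryl halides (and the Negishi coupling of zinc homoenolates with alkenyl halides).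

Step 9
Reactants: 12 (2R,3S,7Z,9S)-12-[(tert-butyldimethylsilyl)oxy]-9-hydroxy-3,7-dimethyl-1,2-bis[(triethylsilyl)oxy]dodec-7-en-10-yn-4-one
Product: 14 methyl (aR,5Z,10S,11R)-2-{[(tert-butyldimethylsilyl)oxy]methyl}-6,10-dimethyl-9-oxo-11,12-bis[(triethylsilyl)oxy]dodeca-2,3,5-trienoate, via tert-butyl carbonate 13 (not isolated)
Conditions: Boc2O, DMAP (10 mol %), THF, 0 °C to rt; then MeOH, Pd2(dba)3 (2.5 mol %), PPh3 (10 mol %), CO (5 atm), 40 °C
Reagents that add atoms: carbon monoxide, [C-]#[O+]; methanol, CO; di-tert-butyl dicarbonate, CC(C)(C)OC(=O)OC(=O)OC(C)(C)C (its atoms stay only in 13)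
Why: Palladium-catalysed SN2′ alkoxycarbonylation of a propargylic carbonate (Tsuji-type): zerovalent palladium ionizes the carbonate anti to the leaving group to an allenylpalladium species that inserts CO and is trapped by methanol, so the C6 configuration is relayed into the allene axis (aR) and C12 is installed on C11.

Step 10
Reactants: 14 methyl (aR,5Z,10S,11R)-2-{[(tert-butyldimethylsilyl)oxy]methyl}-6,10-dimethyl-9-oxo-11,12-bis[(triethylsilyl)oxy]dodeca-2,3,5-trienoate
Product: 15 (5R)-3-{[(tert-butyldimethylsilyl)oxy]methyl}-4-iodo-5-[(1Z,6S,7R)-2,6-dimethyl-5-oxo-7,8-bis(triethylsilyloxy)oct-1-en-1-yl]furan-2(5H)-one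
Conditions: I2 (2.5 equiv), NaHCO3 (3 equiv), MeCN/H2O 15:1, rt, dark
Reagents that add atoms: iodine, I-I; water, O
Why: Iodolactonization of a 2,3-allenoate: iodonium formation at C6=C7 and anti attack of the ester carbonyl oxygen at C6 give a cyclic oxocarbenium ion that water hydrolyses to the 4-iodobutenolide, so the allene axis becomes the C6 stereocentre (6R, overall inversion of the carbinol of 12) and C7 gains the iodide needed for ring closure.

Step 11
Reactants: 15 (5R)-3-{[(tert-butyldimethylsilyl)oxy]methyl}-4-iodo-5-[(1Z,6S,7R)-2,6-dimethyl-5-oxo-7,8-bis(triethylsilyloxy)oct-1-en-1-yl]furan-2(5H)-one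
Product: 16 (2R,3S,7Z)-8-[(2R)-4-{[(tert-butyldimethylsilyl)oxy]methyl}-3-iodo-5-oxo-2,5-dihydrofuran-2-yl]-3,7-dimethyl-4-oxo-2-[(triethylsilyl)oxy]oct-7-enal
Conditions: (COCl)2 (4 equiv), DMSO (8 equiv), CH2Cl2, −78 to −40 °C; then Et3N, −78 to 0 °C
Reagents that add atoms: none
Why: Swern oxidation applied directly to a primary silyl ether: the chlorosulfonium reagent cleaves the unhindered primary triethylsilyl ether and oxidizes it in place to the C8 aldehyde, while the secondary triethylsilyl ether, the tert-butyldimethylsilyl ether and the C6, C9 and C10 centres survive at low temperature.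

Step 12
Reactants: 16 (2R,3S,7Z)-8-[(2R)-4-{[(tert-butyldimethylsilyl)oxy]methyl}-3-iodo-5-oxo-2,5-dihydrofuran-2-yl]-3,7-dimethyl-4-oxo-2-[(triethylsilyl)oxy]oct-7-enal
Product: 17 (4S,5R,6S,10Z,11aR)-3-{[(tert-butyldimethylsilyl)oxy]methyl}-4-hydroxy-6,10-dimethyl-5-[(triethylsilyl)oxy]-4,5,6,8,9,11a-hexahydrocyclodeca[b]furan-2,7-dione
Conditions: CrCl2 (8 equiv), NiCl2 (5 mol %), DMSO, rt, 3 mM, slow addition of 16
Reagents that add atoms: none
Why: Nozaki–Hiyama–Kishi macrocyclization: zerovalent nickel inserts into the activated C7–I bond and transmetalation gives a non-basic alkenylchromium species (trivalent chromium), a β-acylvinyl donor that adds to the C8 aldehyde in preference to the C1 ketone and closes the ten-membered ring, the new C8 carbinol being set 8S by Felkin–Anh attack anti to the C9 silyloxy group.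

Step 13
Reactants: 17 (4S,5R,6S,10Z,11aR)-3-{[(tert-butyldimethylsilyl)oxy]methyl}-4-hydroxy-6,10-dimethyl-5-[(triethylsilyl)oxy]-4,5,6,8,9,11a-hexahydrocyclodeca[b]furan-2,7-dione
Product: 18 (4R,5R,6S,10Z,11aR)-3-{[(tert-butyldimethylsilyl)oxy]methyl}-6,10-dimethyl-2,7-dioxo-5-[(triethylsilyl)oxy]-2,4,5,6,7,8,9,11a-octahydrocyclodeca[b]furan-4-yl 2-methylprop-2-enoate
Conditions: methacrylic acid (3 equiv), PPh3 (3 equiv), DIAD (3 equiv), toluene, 0 °C to rt
Reagents that add atoms: methacrylic acid, C=C(C)C(=O)O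
Why: Mitsunobu esterification: the alkoxyphosphonium of the C8 alcohol is displaced by methacrylate in an SN2 reaction next to the butenolide π-system, so the ester enters with inversion (8S to 8R) and the other centres are untouched.

Step 14
Reactants: 18 (4R,5R,6S,10Z,11aR)-3-{[(tert-butyldimethylsilyl)oxy]methyl}-6,10-dimethyl-2,7-dioxo-5-[(triethylsilyl)oxy]-2,4,5,6,7,8,9,11a-octahydrocyclodeca[b]furan-4-yl 2-methylprop-2-enoate
Product: 19 (4R,5R,6S,10Z,11aR)-5-hydroxy-3-(hydroxymethyl)-6,10-dimethyl-2,7-dioxo-2,4,5,6,7,8,9,11a-octahydrocyclodeca[b]furan-4-yl 2-methylprop-2-enoate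
Conditions: HF·pyridine, pyridine, THF, 0 °C to rt
Reagents that add atoms: none
Why: Fluoride-mediated desilylation: buffered HF·pyridine removes both silyl ethers under mildly acidic conditions that avoid C8-to-C9 acyl migration, retro-aldol cleavage of the β-hydroxy ketone and epimerization at C6.

Step 15
Reactants: 19 (4R,5R,6S,10Z,11aR)-5-hydroxy-3-(hydroxymethyl)-6,10-dimethyl-2,7-dioxo-2,4,5,6,7,8,9,11a-octahydrocyclodeca[b]furan-4-yl 2-methylprop-2-enoate
Product: 20 (4R,5R,6S,10Z,11aR)-3-(acetoxymethyl)-5-hydroxy-6,10-dimethyl-2,7-dioxo-2,4,5,6,7,8,9,11a-octahydrocyclodeca[b]furan-4-yl 2-methylprop-2-enoate (CNP0164859.1)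
Conditions: AcCl (1.1 equiv), 2,4,6-collidine, CH2Cl2, −78 to −40 °C
Reagents that add atoms: acetyl chloride, CC(Cl)=O
Why: Chemoselective acylation: at low temperature with a hindered base, acetyl chloride reacts only with the unhindered primary allylic C13 hydroxyl and not with the hindered secondary C9 hydroxyl, giving the target with all four stereocentres (6R, 8R, 9R, 10S) in place.

**Compound list**

1 | dimethyl (R)-malate | COC(=O)C[C@H](C(=O)OC)O | starting material
2 | dimethyl (2R,3S)-2-hydroxy-3-methylbutanedioate | COC(=O)[C@@H](C)[C@H](C(=O)OC)O | intermediate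
3 | methyl (2S,3R)-3,4-dihydroxy-2-methylbutanoate | COC(=O)[C@@H](C)[C@H](CO)O | intermediate
4 | methyl (2S,3R)-2-methyl-3,4-bis(triethylsilyloxy)butanoate | COC(=O)[C@@H](C)[C@H](CO[Si](CC)(CC)CC)O[Si](CC)(CC)CC | intermediate
5 | 1-[(2S,3R)-3,4-bis(triethylsilyloxy)butan-2-yl]cyclopropan-1-ol | OC1(CC1)[C@@H](C)[C@H](CO[Si](CC)(CC)CC)O[Si](CC)(CC)CC | intermediate
6 | but-2-yn-1-ol | CC#CCO | starting material
7 | sodium 2,2-bis(2-methoxyethoxy)-3-methyl-2,5-dihydro-1,2-oxaaluminol-2-uide (cyclic alkenylaluminate, not isolated) | CC1=CCO[Al-]1(OCCOC)OCCOC.[Na+] | intermediate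
8 | (Z)-3-iodobut-2-en-1-ol | C/C(I)=C/CO | intermediate
9 | (Z)-3-iodobut-2-enal | C/C(I)=C/C=O | intermediate
10 | tert-butyldimethyl(prop-2-yn-1-yloxy)silane | C#CCO[Si](C)(C)C(C)(C)C | starting material
11 | (2Z,4S)-7-[(tert-butyldimethylsilyl)oxy]-2-iodohept-2-en-5-yn-4-ol | O[C@H](C#CCO[Si](C)(C)C(C)(C)C)/C=C(/C)I | intermediate
12 | (2R,3S,7Z,9S)-12-[(tert-butyldimethylsilyl)oxy]-9-hydroxy-3,7-dimethyl-1,2-bis[(triethylsilyl)oxy]dodec-7-en-10-yn-4-one | O[C@H](C#CCO[Si](C)(C)C(C)(C)C)/C=C(/C)CCC(=O)[C@@H](C)[C@H](CO[Si](CC)(CC)CC)O[Si](CC)(CC)CC | intermediate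
13 | tert-butyl (4S,5Z,10S,11R)-1-[(tert-butyldimethylsilyl)oxy]-6,10-dimethyl-9-oxo-11,12-bis[(triethylsilyl)oxy]dodec-5-en-2-yn-4-yl carbonate (not isolated) | CC(C)(C)OC(=O)O[C@H](C#CCO[Si](C)(C)C(C)(C)C)/C=C(/C)CCC(=O)[C@@H](C)[C@H](CO[Si](CC)(CC)CC)O[Si](CC)(CC)CC | intermediate
14 | methyl (aR,5Z,10S,11R)-2-{[(tert-butyldimethylsilyl)oxy]methyl}-6,10-dimethyl-9-oxo-11,12-bis[(triethylsilyl)oxy]dodeca-2,3,5-trienoate | [H]C(/C=C(/C)CCC(=O)[C@@H](C)[C@H](CO[Si](CC)(CC)CC)O[Si](CC)(CC)CC)=[C@@]=C(CO[Si](C)(C)C(C)(C)C)C(=O)OC | intermediate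
15 | (5R)-3-{[(tert-butyldimethylsilyl)oxy]methyl}-4-iodo-5-[(1Z,6S,7R)-2,6-dimethyl-5-oxo-7,8-bis(triethylsilyloxy)oct-1-en-1-yl]furan-2(5H)-one | IC1=C(CO[Si](C)(C)C(C)(C)C)C(=O)O[C@@H]1/C=C(/C)CCC(=O)[C@@H](C)[C@H](CO[Si](CC)(CC)CC)O[Si](CC)(CC)CC | intermediate
16 | (2R,3S,7Z)-8-[(2R)-4-{[(tert-butyldimethylsilyl)oxy]methyl}-3-iodo-5-oxo-2,5-dihydrofuran-2-yl]-3,7-dimethyl-4-oxo-2-[(triethylsilyl)oxy]oct-7-enal | IC1=C(CO[Si](C)(C)C(C)(C)C)C(=O)O[C@@H]1/C=C(/C)CCC(=O)[C@@H](C)[C@H](C=O)O[Si](CC)(CC)CC | intermediate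
17 | (4S,5R,6S,10Z,11aR)-3-{[(tert-butyldimethylsilyl)oxy]methyl}-4-hydroxy-6,10-dimethyl-5-[(triethylsilyl)oxy]-4,5,6,8,9,11a-hexahydrocyclodeca[b]furan-2,7-dione (C8-epi alcohol) | O[C@H]1C2=C(CO[Si](C)(C)C(C)(C)C)C(=O)O[C@@H]2/C=C(/C)CCC(=O)[C@@H](C)[C@H]1O[Si](CC)(CC)CC | intermediate
18 | (4R,5R,6S,10Z,11aR)-3-{[(tert-butyldimethylsilyl)oxy]methyl}-6,10-dimethyl-2,7-dioxo-5-[(triethylsilyl)oxy]-2,4,5,6,7,8,9,11a-octahydrocyclodeca[b]furan-4-yl 2-methylprop-2-enoate | C=C(C)C(=O)O[C@@H]1C2=C(CO[Si](C)(C)C(C)(C)C)C(=O)O[C@@H]2/C=C(/C)CCC(=O)[C@@H](C)[C@H]1O[Si](CC)(CC)CC | intermediate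
19 | (4R,5R,6S,10Z,11aR)-5-hydroxy-3-(hydroxymethyl)-6,10-dimethyl-2,7-dioxo-2,4,5,6,7,8,9,11a-octahydrocyclodeca[b]furan-4-yl 2-methylprop-2-enoate | C=C(C)C(=O)O[C@@H]1C2=C(CO)C(=O)O[C@@H]2/C=C(/C)CCC(=O)[C@@H](C)[C@H]1O | intermediate
20 | (4R,5R,6S,10Z,11aR)-3-(acetoxymethyl)-5-hydroxy-6,10-dimethyl-2,7-dioxo-2,4,5,6,7,8,9,11a-octahydrocyclodeca[b]furan-4-yl 2-methylprop-2-enoate (CNP0164859.1) | C=C(C)C(=O)O[C@@H]1C2=C(COC(C)=O)C(=O)O[C@@H]2/C=C(/C)CCC(=O)[C@@H](C)[C@H]1O | target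

**Step count and risks**

Total steps: 15. Longest linear sequence: 12 (steps 1–4, then 8–15).

Most likely to fail, step 8 (homoenolate–alkenyl iodide coupling). β-Hydride elimination of the β-ketoalkylpalladium to an enone, or base-induced loss of the C9 silyloxy group, could dominate. The fallback sets out from 5 and comes back at 12, replacing catalytic C–C cleavage by a preformed organozinc. Ring-opening iodination of 5 with N-iodosuccinimide (CH2Cl2, 0 °C) gives the β-iodo ketone (4S,5R)-1-iodo-4-methyl-5,6-bis(triethylsilyloxy)hexan-3-one F1. Zinc insertion (Zn dust, LiCl, THF, rt) gives the zinc homoenolate iodo[(4S,5R)-4-methyl-3-oxo-5,6-bis(triethylsilyloxy)hexyl]zinc F2. Negishi coupling of F2 with alkenyl iodide 11 (Pd(PPh3)4, THF, rt) then gives 12.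

Most likely to fail, step 12 (ten-membered ring closure). Oligomerization, poor or reversed C8 selectivity, or migration of the lactone from O6 to the new O8 are the hazards. If the 8R alcohol forms instead, it is acylated directly with retention. The fallback sets out from 16 and comes back at 18, closing the ring by acylation and setting C8 by reduction.
- Oxidation (NaClO2, NaH2PO4, 2-methylbut-2-ene) gives (2R,3S,7Z)-8-[(2R)-4-{[(tert-butyldimethylsilyl)oxy]methyl}-3-iodo-5-oxo-2,5-dihydrofuran-2-yl]-3,7-dimethyl-4-oxo-2-[(triethylsilyl)oxy]oct-7-enoic acid F3.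
- Thioesterification (EtSH, EDC·HCl, DMAP) gives the S-ethyl thioester of that acid F4.
- Zinc insertion into the activated C7–I bond (Zn dust, LiCl, THF) gives the butenolid-4-ylzinc iodide of the thioester F5.
- Intramolecular Fukuyama ketone coupling (PdCl2(PPh3)2, toluene, high dilution) gives (5R,6S,10Z,11aR)-3-{[(tert-butyldimethylsilyl)oxy]methyl}-6,10-dimethyl-5-[(triethylsilyl)oxy]-5,6,8,9-tetrahydrocyclodeca[b]furan-2,4,7(11aH)-trione F6.
- Catalyst-controlled 1,2-reduction of the C8 ketone (CBS oxazaborolidine, BH3·SMe2, −40 °C; this is also the Felkin sense) gives the 8R alcohol (4R,5R,6S,10Z,11aR)-3-{[(tert-butyldimethylsilyl)oxy]methyl}-4-hydroxy-6,10-dimethyl-5-[(triethylsilyl)oxy]-4,5,6,8,9,11a-hexahydrocyclodeca[b]furan-2,7-dione F7.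
- Methacrylic anhydride/DMAP then gives 18 with retention.

Most likely to fail, step 13 (Mitsunobu inversion at a hindered ring carbinol). Elimination, or no reaction because of the neighbouring silyl ether, is the risk. The fallback sets out from 17 and comes back at 18 by sulfonate displacement. Chloromethanesulfonyl chloride and pyridine (0 °C) give (4S,5R,6S,10Z,11aR)-3-{[(tert-butyldimethylsilyl)oxy]methyl}-6,10-dimethyl-2,7-dioxo-5-[(triethylsilyl)oxy]-2,4,5,6,7,8,9,11a-octahydrocyclodeca[b]furan-4-yl chloromethanesulfonate F8. Displacement with CsO2CC(CH3)=CH2 and 18-crown-6 in toluene at 40 °C (SN2, inversion) then gives 18.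

**Further compounds**

F1 | step 8 | (4S,5R)-1-iodo-4-methyl-5,6-bis(triethylsilyloxy)hexan-3-one | ICCC(=O)[C@@H](C)[C@H](CO[Si](CC)(CC)CC)O[Si](CC)(CC)CC
F2 | step 8 | iodo[(4S,5R)-4-methyl-3-oxo-5,6-bis(triethylsilyloxy)hexyl]zinc | I[Zn]CCC(=O)[C@@H](C)[C@H](CO[Si](CC)(CC)CC)O[Si](CC)(CC)CC
F3 | step 12 | (2R,3S,7Z)-8-[(2R)-4-{[(tert-butyldimethylsilyl)oxy]methyl}-3-iodo-5-oxo-2,5-dihydrofuran-2-yl]-3,7-dimethyl-4-oxo-2-[(triethylsilyl)oxy]oct-7-enoic acid | IC1=C(CO[Si](C)(C)C(C)(C)C)C(=O)O[C@@H]1/C=C(/C)CCC(=O)[C@@H](C)[C@H](C(=O)O)O[Si](CC)(CC)CC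
F4 | step 12 | S-ethyl (2R,3S,7Z)-8-[(2R)-4-{[(tert-butyldimethylsilyl)oxy]methyl}-3-iodo-5-oxo-2,5-dihydrofuran-2-yl]-3,7-dimethyl-4-oxo-2-[(triethylsilyl)oxy]oct-7-enethioate | IC1=C(CO[Si](C)(C)C(C)(C)C)C(=O)O[C@@H]1/C=C(/C)CCC(=O)[C@@H](C)[C@H](C(=O)SCC)O[Si](CC)(CC)CC
F5 | step 12 | iodo{(2R)-4-{[(tert-butyldimethylsilyl)oxy]methyl}-2-[(1Z,6S,7R)-8-(ethylsulfanyl)-2,6-dimethyl-5,8-dioxo-7-[(triethylsilyl)oxy]oct-1-en-1-yl]-5-oxo-2,5-dihydrofuran-3-yl}zinc | I[Zn]C1=C(CO[Si](C)(C)C(C)(C)C)C(=O)O[C@@H]1/C=C(/C)CCC(=O)[C@@H](C)[C@H](C(=O)SCC)O[Si](CC)(CC)CC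
F6 | step 12 | (5R,6S,10Z,11aR)-3-{[(tert-butyldimethylsilyl)oxy]methyl}-6,10-dimethyl-5-[(triethylsilyl)oxy]-5,6,8,9-tetrahydrocyclodeca[b]furan-2,4,7(11aH)-trione | O=C1C2=C(CO[Si](C)(C)C(C)(C)C)C(=O)O[C@@H]2/C=C(/C)CCC(=O)[C@@H](C)[C@H]1O[Si](CC)(CC)CC
F7 | step 12 | (4R,5R,6S,10Z,11aR)-3-{[(tert-butyldimethylsilyl)oxy]methyl}-4-hydroxy-6,10-dimethyl-5-[(triethylsilyl)oxy]-4,5,6,8,9,11a-hexahydrocyclodeca[b]furan-2,7-dione | O[C@@H]1C2=C(CO[Si](C)(C)C(C)(C)C)C(=O)O[C@@H]2/C=C(/C)CCC(=O)[C@@H](C)[C@H]1O[Si](CC)(CC)CC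
F8 | step 13 | (4S,5R,6S,10Z,11aR)-3-{[(tert-butyldimethylsilyl)oxy]methyl}-6,10-dimethyl-2,7-dioxo-5-[(triethylsilyl)oxy]-2,4,5,6,7,8,9,11a-octahydrocyclodeca[b]furan-4-yl chloromethanesulfonate | ClCS(=O)(=O)O[C@H]1C2=C(CO[Si](C)(C)C(C)(C)C)C(=O)O[C@@H]2/C=C(/C)CCC(=O)[C@@H](C)[C@H]1O[Si](CC)(CC)CC
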